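**Plan**

- Target in flavone numbering (rings A, C, B): 5-hydroxy-6,7-dimethoxy-2-(2,3,4,5-tetramethoxyphenyl)chromen-4-one. Retrosynthetically the 5-OH goes back to a 5-OMe and the 6-OMe to a free 6-OH; ring C is then cut at O1–C8a, the open β-diketone at C2–C3, and last the two aryl–carbonyl bonds (C4–C4a and C2–C1').
- Forward: the ring A acetophenone (from 2,6-dimethoxyphenol by O-acetylation, Friedel–Crafts acetylation, deacetylation) and the ring B methyl ester (from 1,2,3,4-tetramethoxybenzene by lithiation and methoxycarbonylation) are joined by a Claisen condensation. Ring C, the only ring that has to be built, is then closed oxidatively at O1–C8a; O-methylation and chelation-directed cleavage of the 5-methyl ether finish the route.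
- Enabling feature: C8a of ring A is para to the C6 oxygen. A free C6 hydroxyl between the C5 and C7 methoxy groups therefore gives, on two-electron oxidation, a cation whose only hydrogen-bearing electrophilic carbon is C8a, within reach of the enol oxygen on C2.
- Stereochemistry: none to set; the target has no stereocentre and no stereogenic double bond.

Key step: step 6

Assumption: 2,6-dimethoxyphenol and 1,2,3,4-tetramethoxybenzene are taken as catalogue chemicals, and each 1,3-diketone is drawn as its diketo form although it will be largely enolised.

**Step 1**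
Reactants: 1 2,6-dimethoxyphenol
Product: 2 2,6-dimethoxyphenyl acetate
Conditions: Ac2O, pyridine, DMAP (cat.), CH2Cl2, 0 °C to rt
Reagents that add atoms: acetic anhydride CC(=O)OC(C)=O
Why: Base-mediated O-acetylation (nucleophilic acyl substitution) of the phenol should be clean and turns the strongest donor of the ring into a weak one, so that the two methoxy groups steer the next step.

**Step 2**
Reactants: 2 2,6-dimethoxyphenyl acetate
Product: 3 3-acetyl-2,6-dimethoxyphenyl acetate
Conditions: AcCl, TiCl4, CH2Cl2, −10 °C to 0 °C; cold dilute HCl work-up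
Reagents that add atoms: acetyl chloride CC(=O)Cl
Why: Friedel–Crafts acylation should take place at C3, which is ortho to one methoxy group and para to the other, whereas C4 is meta to both and only para to the weakly donating acetoxy group; TiCl4 at or below 0 °C should spare the methoxy group next to the new ketone.

**Step 3**
Reactants: 3 3-acetyl-2,6-dimethoxyphenyl acetate
Product: 4 1-(3-hydroxy-2,4-dimethoxyphenyl)ethanone
Conditions: K2CO3 (cat.), MeOH, rt
Reagents that add atoms: none
Why: Carbonate-catalysed transesterification with methanol should remove the aryl acetate, a far better acyl donor than the aryl methyl ketone, without touching the ketone or the methyl ethers.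

**Step 4**
Reactants: 5 1,2,3,4-tetramethoxybenzene
Product: 7 methyl 2,3,4,5-tetramethoxybenzoate, via 2,3,4,5-tetramethoxyphenyllithium 6 (not isolated)
Conditions: n-BuLi, TMEDA, THF, 0 °C; then added by cannula to ClCO2Me (3 equiv), THF, −78 °C
Reagents that add atoms: methyl chloroformate COC(=O)Cl; n-butyllithium [Li]CCCC (supplies only the lithium of 6)
Why: Directed ortho-metalation should lithiate one of the two equivalent ring hydrogens, each next to a methoxy group, and inverse addition of the aryllithium to excess chloroformate at low temperature should stop the acyl substitution at the ester.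

**Step 5**
Reactants: 4 1-(3-hydroxy-2,4-dimethoxyphenyl)ethanone; 7 methyl 2,3,4,5-tetramethoxybenzoate
Product: 9 1-(3-hydroxy-2,4-dimethoxyphenyl)-3-(2,3,4,5-tetramethoxyphenyl)propane-1,3-dione, via dilithium phenoxide-enolate 8 (not isolated)
Conditions: LiN(SiMe3)2 (3.3 equiv), THF, −78 °C to −20 °C; then 7, −78 °C to rt; 1 M HCl work-up
Reagents that add atoms: lithium bis(trimethylsilyl)amide [Li]N([Si](C)(C)C)[Si](C)(C)C (supplies only the lithium of 8)
Why: Crossed Claisen condensation: the excess amide base should turn 4 into its phenoxide-enolate, whose carbon terminus is acylated by the non-enolisable ester 7, and deprotonation of the β-diketone formed pulls the equilibrium to the product while the phenoxide stays a spectator.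

**Step 6**
Reactants: 9 1-(3-hydroxy-2,4-dimethoxyphenyl)-3-(2,3,4,5-tetramethoxyphenyl)propane-1,3-dione
Product: 12 6-hydroxy-5,7-dimethoxy-2-(2,3,4,5-tetramethoxyphenyl)chromen-4-one, via ring A phenoxonium cation 10 (not isolated), via 8a-H cyclohexadienone 11 (not isolated)
Conditions: graphite anode, Pt cathode, undivided cell, constant current (about 5 mA cm−2, 2.1 F mol−1), Bu4NPF6 (0.1 M), HFIP, 0.02 M in 9, rt
Reagents that add atoms: none
Why: Proposed new method: the ring A phenol is the most easily oxidised site of 9 (ring B is fully methylated and carries the deactivating acyl group), so loss of two electrons and one proton at the anode should give cation 10, whose charge sits on C5 and C7 (both methoxylated) and on C8a (hydrogen-bearing, para to the C6 oxygen). The enol oxygen on C2 then adds to C8a, a 6-exo-trig closure with respect to the C8=C8a bond of the cation that forms ring C as the pyranone and gives dienone 11; loss of the C8a proton restores aromatic ring A in 12 while the cathode releases H2. The closest known reaction types are the anodic oxidation of 2,6-dimethoxyphenols to phenoxonium ions that oxygen nucleophiles capture at the para carbon, and the anodic dehydrogenative lactonisation of biaryl-2-carboxylic acids; closure of a chromone by an enol oxygen in this way has not been described. No stereocentre remains, because C8a of 11 is sp3 only in passing. The step needs four selectivities: ring A must be oxidised before ring B (secured by the free phenol); capture must be para and not ortho (addition at the methoxylated C5 would also make a six-membered ring, but gives a ketal that cannot aromatise and should revert in the ionising solvent, whereas capture at C8a is made irreversible by proton loss); oxygen and not carbon must attack (C3 could reach ring A only through a four-membered ring); and further oxidation of 12 must be held back (charge limited to about 2 F per mole, dilute solution, a poorly nucleophilic solvent, and a base-free medium so that the more oxidisable diketonate never builds up).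

**Step 7**
Reactants: 12 6-hydroxy-5,7-dimethoxy-2-(2,3,4,5-tetramethoxyphenyl)chromen-4-one
Product: 13 5,6,7-trimethoxy-2-(2,3,4,5-tetramethoxyphenyl)chromen-4-one
Conditions: MeI, K2CO3, acetone, reflux
Reagents that add atoms: iodomethane CI
Why: Williamson-type O-methylation (SN2) of the only acidic hydroxyl should go to completion, since the phenoxide is flanked by two methoxy groups but the electrophile is small.

**Step 8**
Reactants: 13 5,6,7-trimethoxy-2-(2,3,4,5-tetramethoxyphenyl)chromen-4-one
Product: 15 5-hydroxy-6,7-dimethoxy-2-(2,3,4,5-tetramethoxyphenyl)chromen-4-one (agecorynin F), via 5-O-dichloroboryl chelate 14 (not isolated)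
Conditions: BCl3 (1.5 equiv, 1 M in CH2Cl2), CH2Cl2, −78 °C to 0 °C; then H2O, rt
Reagents that add atoms: boron trichloride ClB(Cl)Cl (supplies only the boron and chlorine of 14)
Why: Chelation-controlled Lewis-acid ether cleavage: BCl3 bound between the C4 carbonyl and the peri C5 methoxy oxygen should lose chloromethane from that ether alone to give chelate 14, which water hydrolyses, while the six methoxy groups without a neighbouring carbonyl should survive at low temperature and limited reagent.

**Compound list**

1 | 2,6-dimethoxyphenol | COc1cccc(OC)c1O | starting material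
2 | 2,6-dimethoxyphenyl acetate | COc1cccc(OC)c1OC(C)=O | intermediate
3 | 3-acetyl-2,6-dimethoxyphenyl acetate | CC(=O)Oc1c(OC)ccc(C(C)=O)c1OC | intermediate
4 | 1-(3-hydroxy-2,4-dimethoxyphenyl)ethanone | CC(=O)c1ccc(OC)c(O)c1OC | intermediate
5 | 1,2,3,4-tetramethoxybenzene | COc1ccc(OC)c(OC)c1OC | starting material
6 | 2,3,4,5-tetramethoxyphenyllithium | [Li]c1cc(OC)c(OC)c(OC)c1OC | intermediate
7 | methyl 2,3,4,5-tetramethoxybenzoate | COC(=O)c1cc(OC)c(OC)c(OC)c1OC | intermediate
8 | dilithium 2,6-dimethoxy-3-(1-oxidoethenyl)phenolate (phenoxide-enolate of 4) | [Li+].[Li+].C=C([O-])c1ccc(OC)c([O-])c1OC | intermediate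
9 | 1-(3-hydroxy-2,4-dimethoxyphenyl)-3-(2,3,4,5-tetramethoxyphenyl)propane-1,3-dione | COc1cc(C(=O)CC(=O)c2ccc(OC)c(O)c2OC)c(OC)c(OC)c1OC | intermediate
10 | ring A phenoxonium cation of 9, drawn with the charge on the carbon para to the oxygen (the future C8a) | COC1=C[CH+]C(C(=O)CC(=O)c2cc(OC)c(OC)c(OC)c2OC)=C(OC)C1=O | intermediate
11 | 5,7-dimethoxy-2-(2,3,4,5-tetramethoxyphenyl)-8aH-chromene-4,6-dione (8a-H cyclohexadienone, racemic and transient) | COC1=CC2OC(c3cc(OC)c(OC)c(OC)c3OC)=CC(=O)C2=C(OC)C1=O | intermediate
12 | 6-hydroxy-5,7-dimethoxy-2-(2,3,4,5-tetramethoxyphenyl)chromen-4-one | COc1cc(-c2cc(=O)c3c(OC)c(O)c(OC)cc3o2)c(OC)c(OC)c1OC | intermediate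
13 | 5,6,7-trimethoxy-2-(2,3,4,5-tetramethoxyphenyl)chromen-4-one | COc1cc(-c2cc(=O)c3c(OC)c(OC)c(OC)cc3o2)c(OC)c(OC)c1OC | intermediate
14 | 5-O-dichloroboryl chelate of the 5-hydroxyflavone (aryloxy-dichloroborane, boron also bound to the C4 carbonyl) | COc1cc(-c2cc(=O)c3c(OB(Cl)Cl)c(OC)c(OC)cc3o2)c(OC)c(OC)c1OC | intermediate
15 | agecorynin F, 5-hydroxy-6,7-dimethoxy-2-(2,3,4,5-tetramethoxyphenyl)chromen-4-one | COc1cc(-c2cc(=O)c3c(O)c(OC)c(OC)cc3o2)c(OC)c(OC)c1OC | target

**Step count and risks**

Total steps: 8. Longest linear sequence: 7 steps (steps 1, 2, 3, 5, 6, 7, 8, from 2,6-dimethoxyphenol); the branch from 1,2,3,4-tetramethoxybenzene runs through 5 steps (4, 5, 6, 7, 8).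

Steps most likely to fail:

Step 6 (the proposed anodic ring closure). The process most likely to spoil it is further oxidation of the cyclised phenol 12, which keeps its free hydroxyl and is probably no harder to oxidise than 9. Intermolecular coupling of cation 10 that coats the anode is the second concern. The fallback uses known chemistry, sets out from 5 and returns at 13. Aryllithium 6 is generated as in step 4 but quenched with DMF to give 2,3,4,5-tetramethoxybenzaldehyde F1. Claisen–Schmidt condensation (KOH, EtOH, rt) of this aldehyde with the catalogue ketone 1-(6-hydroxy-2,3,4-trimethoxyphenyl)ethanone F2 should give (E)-1-(6-hydroxy-2,3,4-trimethoxyphenyl)-3-(2,3,4,5-tetramethoxyphenyl)prop-2-en-1-one F3. I2 (cat.) in DMSO at 120 °C should then close ring C by oxa-Michael addition and dehydrogenation to give 13, after which step 8 follows unchanged. In this variant the O1–C8a bond is bought with the phenol and ring C closes at O1–C2.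

Step 2 (Friedel–Crafts acetylation). The likely failure is Lewis-acid cleavage of the methoxy group that ends up between the new, chelating ketone and the acetoxy group, or acetyl transfer between oxygen and carbon that gives mixtures. The fallback sets out from 1 and returns at 4. Compound 1 is protected with MOMCl and i-Pr2NEt as 2-(methoxymethoxy)-1,3-dimethoxybenzene F4. n-BuLi and TMEDA in THF at 0 °C should lithiate next to a methoxy group, the only kind of ring position with an adjacent directing oxygen, to give [3-(methoxymethoxy)-2,4-dimethoxyphenyl]lithium F5. Acylation by N-methoxy-N-methylacetamide should give 1-[3-(methoxymethoxy)-2,4-dimethoxyphenyl]ethanone F6, and HCl in MeOH removes the acetal to deliver 4. No strong Lewis acid is involved and the position is fixed by the directing group.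

Step 5 (Claisen condensation on the unprotected phenol). The phenoxide-enolate 8 may aggregate or precipitate, so that C-acylation by the ortho-substituted ester stalls and self-condensation of the ketone takes over. The fallback sets out from 4 and returns at 9. Compound 4 is benzylated (BnBr, K2CO3, DMF) to 1-[3-(benzyloxy)-2,4-dimethoxyphenyl]ethanone F7. LiN(SiMe3)2 (2.2 equiv) in THF gives lithium 1-[3-(benzyloxy)-2,4-dimethoxyphenyl]ethenolate F8, which is acylated by 7 to 1-[3-(benzyloxy)-2,4-dimethoxyphenyl]-3-(2,3,4,5-tetramethoxyphenyl)propane-1,3-dione F9. Hydrogenolysis (H2, Pd/C, EtOAc, rt) frees the phenol and gives 9.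

**Further compounds**

F1 | step 6 | 2,3,4,5-tetramethoxybenzaldehyde | COc1cc(C=O)c(OC)c(OC)c1OC
F2 | step 6 | 1-(6-hydroxy-2,3,4-trimethoxyphenyl)ethanone | CC(=O)c1c(O)cc(OC)c(OC)c1OC
F3 | step 6 | (E)-1-(6-hydroxy-2,3,4-trimethoxyphenyl)-3-(2,3,4,5-tetramethoxyphenyl)prop-2-en-1-one | COc1cc(/C=C/C(=O)c2c(O)cc(OC)c(OC)c2OC)c(OC)c(OC)c1OC
F4 | step 2 | 2-(methoxymethoxy)-1,3-dimethoxybenzene | COCOc1c(OC)cccc1OC
F5 | step 2 | [3-(methoxymethoxy)-2,4-dimethoxyphenyl]lithium | [Li]c1ccc(OC)c(OCOC)c1OC
F6 | step 2 | 1-[3-(methoxymethoxy)-2,4-dimethoxyphenyl]ethanone | CC(=O)c1ccc(OC)c(OCOC)c1OC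
F7 | step 5 | 1-[3-(benzyloxy)-2,4-dimethoxyphenyl]ethanone | CC(=O)c1ccc(OC)c(OCc2ccccc2)c1OC
F8 | step 5 | lithium 1-[3-(benzyloxy)-2,4-dimethoxyphenyl]ethenolate | [Li+].C=C([O-])c1ccc(OC)c(OCc2ccccc2)c1OC
F9 | step 5 | 1-[3-(benzyloxy)-2,4-dimethoxyphenyl]-3-(2,3,4,5-tetramethoxyphenyl)propane-1,3-dione | COc1cc(C(=O)CC(=O)c2ccc(OC)c(OCc3ccccc3)c2OC)c(OC)c(OC)c1OC
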